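**Retrosynthetic overview**

- The target is a 3,5-dibromo-7-methoxy-1H-indole (unprimed atoms) whose C4 carries N1' of a 2,5-dibromoindole (primed atoms). N1' is bonded to C4, C2' and C7a', and C2' and C7a' stand 1,4 to each other through C3'–C3a'. Both N1'–C2' and N1'–C7a' can therefore be made by condensing a C4 primary amine with the acid and ketone carbonyls of 2-(2-oxocyclohexyl)acetic acid, with the benzo ring C3a'–C7a' carried as a cyclohexene.
- Late disconnections: C3–Br (last, on the N–H lower indole), the N1 tosyl group, C2'–Br (from the lactam carbonyl of an N-aryl oxindole with POBr3), C5'–Br (bromination para to the lactam nitrogen) and the four extra hydrogens of the cyclohexene (DDQ).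
- Key disconnection: the five-membered enelactam ring N1'–C2'–C3'–C3a'–C7a', opened to 5-bromo-7-methoxy-1-tosylindol-4-amine and the keto acid.
- The amine comes from commercial 4-bromo-7-methoxy-1H-indole by N-tosylation, Pd-catalysed amination at C4 with benzophenone imine, and bromination ortho to the amino group (C5).
- Ring order: lower indole (bought), then the five-membered lactam ring on the preformed cyclohexane (key step), then the upper benzene ring by dehydrogenation, then the 2-bromopyrrole ring by aromatisation of the lactam.

Key step: step 4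

Assumption: the target SMILES has no stereodescriptor and the molecule has no stereocentre, so the hindered C4–N1' axis is left uncontrolled and the material is made racemic with respect to it.

**Route**

Step 1
Reactants: 1 4-bromo-7-methoxy-1H-indole
Product: 3 4-bromo-7-methoxy-1-tosyl-1H-indole (tosyl = 4-methylbenzenesulfonyl), via sodium indolide 2 (not isolated)
Conditions: NaH (1.2 equiv), DMF, 0 °C; then TsCl (1.15 equiv), 0 °C to rt
Reagents that add atoms: p-toluenesulfonyl chloride, Cc1ccc(cc1)S(Cl)(=O)=O
Why: Irreversible deprotonation of the indole N–H by NaH gives the sodium indolide 2, which is sulfonylated at nitrogen by TsCl (N-sulfonylation of an indole anion); the tosyl group later keeps the pyrrole ring of the lower indole inert to acid, DDQ and electrophilic bromine.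

Step 2
Reactants: 3 4-bromo-7-methoxy-1-tosyl-1H-indole
Product: 5 7-methoxy-1-tosyl-1H-indol-4-amine, via ketimine 4 (not isolated)
Conditions: Ph2C=NH (1.2 equiv), Pd2(dba)3 (2.5 mol %), rac-BINAP (7.5 mol %), Cs2CO3 (1.5 equiv), toluene, 100 °C; then 2 M aq HCl, THF, rt; NaHCO3 work-up
Reagents that add atoms: benzophenone imine, N=C(c1ccccc1)c1ccccc1
Why: Buchwald–Hartwig amination with benzophenone imine as an ammonia surrogate: zerovalent palladium inserts into the only C–Br bond (C4), the imine nitrogen is coupled, and mild aqueous acid hydrolyses the N-aryl ketimine 4 to the primary amine and benzophenone without touching the sulfonamide or the methyl ether; Cs2CO3 is chosen over an alkoxide base to spare the N-tosyl group.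

Step 3
Reactants: 5 7-methoxy-1-tosyl-1H-indol-4-amine
Product: 6 5-bromo-7-methoxy-1-tosyl-1H-indol-4-amine
Conditions: NBS (1.0 equiv), DMF, −20 °C to 0 °C, dark
Reagents that add atoms: N-bromosuccinimide, O=C1CCC(=O)N1Br
Why: Electrophilic aromatic bromination controlled by the amino group: its para position (C7) carries the methoxy group and one ortho position is the ring-fusion carbon C3a, so C5 is the only open activated site, the tosylated pyrrole ring is deactivated, and one equivalent of NBS at low temperature should limit oxidation of the electron-rich aminoanisole and a second bromination at C6.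

Step 4
Reactants: 6 5-bromo-7-methoxy-1-tosyl-1H-indol-4-amine; 7 2-(2-oxocyclohexyl)acetic acid (racemic, 1.5 equiv)
Product: 9 1-(5-bromo-7-methoxy-1-tosyl-1H-indol-4-yl)-1,3,3a,4,5,6-hexahydro-2H-indol-2-one (racemic), via enamino acid 8 (not isolated)
Conditions: TsOH·H2O (0.2 equiv), xylene, Dean–Stark trap, reflux
Reagents that add atoms: none
Why: This is the acid-catalysed double condensation of a primary arylamine with a γ-keto acid, the lactam counterpart of a Paal–Knorr closure, and its closest known relative is the condensation of 2-(2-oxocyclohexyl)acetic acid or its esters with anilines to bicyclic enelactams. The amine adds to the protonated ketone, the carbinolamine loses water to the imine/enamine 8 (N1'–C7a' formed), and the enamine nitrogen then attacks the carboxyl carbon (N1'–C2' formed) with loss of a second water, both removed azeotropically. The five-membered ring N1'–C2'–C3'–C3a'–C7a' closes by a 5-exo-trig acylation at the carboxyl carbon; if acylation comes first, the same ring closes by 5-exo-trig addition of the amide nitrogen to the ketone followed by dehydration. No stereocentre is set: C3a' comes from racemic 7, is not controlled and is erased in step 5, and any C3a'=C7a' double-bond isomer of 9 is carried forward because it aromatises to the same oxindole. The step needs only chemoselectivity for the C4 amino group, which is secured because the indole nitrogen is blocked as the sulfonamide, the tosylated pyrrole ring does not add to the ketone under TsOH, and the 1,4-relationship of the two carbonyls allows only this lactam; the C7 methoxy group para to the amine raises its nucleophilicity against the two flanking groups (C5–Br and C3a).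

Step 5
Reactants: 9 1-(5-bromo-7-methoxy-1-tosyl-1H-indol-4-yl)-1,3,3a,4,5,6-hexahydro-2H-indol-2-one
Product: 10 1-(5-bromo-7-methoxy-1-tosyl-1H-indol-4-yl)-1,3-dihydro-2H-indol-2-one
Conditions: DDQ (2.3 equiv), 1,4-dioxane, 90 °C
Reagents that add atoms: none
Why: Dehydrogenative aromatisation with DDQ: hydride abstraction from the allylic C6' position of the enamide gives a nitrogen-stabilised allyl cation, proton loss gives a cyclohexadiene, and a second hydride abstraction and deprotonation gives the benzene ring of the oxindole and erases the C3a' stereocentre; DDQ is preferred to palladium on carbon because it leaves the aryl C–Br bond, the sulfonamide and the deactivated lower indole alone.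

Step 6
Reactants: 10 1-(5-bromo-7-methoxy-1-tosyl-1H-indol-4-yl)-1,3-dihydro-2H-indol-2-one
Product: 11 5-bromo-1-(5-bromo-7-methoxy-1-tosyl-1H-indol-4-yl)-1,3-dihydro-2H-indol-2-one
Conditions: NBS (1.05 equiv), MeCN, 0 °C to rt
Reagents that add atoms: N-bromosuccinimide, O=C1CCC(=O)N1Br
Why: Electrophilic aromatic bromination para to the lactam nitrogen (C5'), the position activated by the planar anilide nitrogen of the oxindole, as in the known NBS bromination of N-substituted oxindoles at C5; the lower ring is deactivated by the N-tosyl group, its only free benzenoid position (C6) is flanked by bromine and methoxy, and the polar solvent at low temperature favours ring bromination over α-bromination at C3'.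

Step 7
Reactants: 11 5-bromo-1-(5-bromo-7-methoxy-1-tosyl-1H-indol-4-yl)-1,3-dihydro-2H-indol-2-one
Product: 12 2,5-dibromo-1-(5-bromo-7-methoxy-1-tosyl-1H-indol-4-yl)-1H-indole
Conditions: POBr3 (3 equiv), imidazole (1.2 equiv), ClCH2CH2Cl, 80 °C; aq NaHCO3 work-up
Reagents that add atoms: phosphorus oxybromide, O=P(Br)(Br)Br
Why: Known conversion of an oxindole into a 2-bromoindole with POBr3: the lactam oxygen is phosphorylated, bromide adds at C2' and the phosphate leaves (addition–elimination on a Vilsmeier-type haloiminium), and loss of a C3' proton gives the aromatic 2-bromoindole; imidazole buffers the HBr so that the tosyl group and the methyl ether survive.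

Step 8
Reactants: 12 2,5-dibromo-1-(5-bromo-7-methoxy-1-tosyl-1H-indol-4-yl)-1H-indole
Product: 13 2,5-dibromo-1-(5-bromo-7-methoxy-1H-indol-4-yl)-1H-indole
Conditions: Cs2CO3 (3 equiv), THF/MeOH (2:1), rt to 40 °C
Reagents that add atoms: none
Why: Mild methanolysis of the N-sulfonyl indole, in which methoxide generated by Cs2CO3 attacks sulfur and the bromine-stabilised indolide leaves; the aryl bromides and the 2'-bromoindole are not substituted by methoxide at this temperature.

Step 9
Reactants: 13 2,5-dibromo-1-(5-bromo-7-methoxy-1H-indol-4-yl)-1H-indole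
Product: 15 3,5-dibromo-4-(2,5-dibromo-1H-indol-1-yl)-7-methoxy-1H-indole (target), via potassium indolide 14 (not isolated)
Conditions: KOH (1.2 equiv), DMF, 0 °C; then NBS (1.0 equiv), −20 °C to 0 °C
Reagents that add atoms: N-bromosuccinimide, O=C1CCC(=O)N1Br
Why: Electrophilic bromination at C3 of the potassium indolide 14 of the lower ring, by far the most nucleophilic carbon present; the upper indole has no N–H to deprotonate and its C3' is deactivated by the C2' and C5' bromines and the N-aryl group, so one equivalent of NBS at low temperature should stop at the lower C3.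

**Compound list**

1 | 4-bromo-7-methoxy-1H-indole | COc1ccc(Br)c2cc[nH]c12 | starting material
2 | sodium 4-bromo-7-methoxyindol-1-ide | COc1ccc(Br)c2cc[n-]c12.[Na+] | intermediate
3 | 4-bromo-7-methoxy-1-tosyl-1H-indole | COc1ccc(Br)c2ccn(S(=O)(=O)c3ccc(C)cc3)c12 | intermediate
4 | N-(diphenylmethylidene)-7-methoxy-1-tosyl-1H-indol-4-amine | COc1ccc(N=C(c3ccccc3)c3ccccc3)c2ccn(S(=O)(=O)c3ccc(C)cc3)c12 | intermediate
5 | 7-methoxy-1-tosyl-1H-indol-4-amine | COc1ccc(N)c2ccn(S(=O)(=O)c3ccc(C)cc3)c12 | intermediate
6 | 5-bromo-7-methoxy-1-tosyl-1H-indol-4-amine | COc1cc(Br)c(N)c2ccn(S(=O)(=O)c3ccc(C)cc3)c12 | intermediate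
7 | 2-(2-oxocyclohexyl)acetic acid (racemic) | OC(=O)CC1CCCCC1=O | starting material
8 | 2-{2-[(5-bromo-7-methoxy-1-tosyl-1H-indol-4-yl)amino]cyclohex-2-en-1-yl}acetic acid (racemic) | OC(=O)CC1CCCC=C1Nc1c(Br)cc(OC)c2c1ccn2S(=O)(=O)c1ccc(C)cc1 | intermediate
9 | 1-(5-bromo-7-methoxy-1-tosyl-1H-indol-4-yl)-1,3,3a,4,5,6-hexahydro-2H-indol-2-one (racemic) | O=C1CC2CCCC=C2N1c1c(Br)cc(OC)c2c1ccn2S(=O)(=O)c1ccc(C)cc1 | intermediate
10 | 1-(5-bromo-7-methoxy-1-tosyl-1H-indol-4-yl)-1,3-dihydro-2H-indol-2-one | O=C1Cc2ccccc2N1c1c(Br)cc(OC)c2c1ccn2S(=O)(=O)c1ccc(C)cc1 | intermediate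
11 | 5-bromo-1-(5-bromo-7-methoxy-1-tosyl-1H-indol-4-yl)-1,3-dihydro-2H-indol-2-one | O=C1Cc2cc(Br)ccc2N1c1c(Br)cc(OC)c2c1ccn2S(=O)(=O)c1ccc(C)cc1 | intermediate
12 | 2,5-dibromo-1-(5-bromo-7-methoxy-1-tosyl-1H-indol-4-yl)-1H-indole | COc1cc(Br)c(-n2c(Br)cc3cc(Br)ccc32)c2ccn(S(=O)(=O)c3ccc(C)cc3)c12 | intermediate
13 | 2,5-dibromo-1-(5-bromo-7-methoxy-1H-indol-4-yl)-1H-indole | COc1cc(Br)c(-n2c(Br)cc3cc(Br)ccc32)c2cc[nH]c12 | intermediate
14 | potassium 5-bromo-4-(2,5-dibromo-1H-indol-1-yl)-7-methoxyindol-1-ide | COc1cc(Br)c(-n2c(Br)cc3cc(Br)ccc32)c2cc[n-]c12.[K+] | intermediate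
15 | 3,5-dibromo-4-(2,5-dibromo-1H-indol-1-yl)-7-methoxy-1H-indole (CNP0191258.0) | COc1cc(Br)c(-n2c(Br)cc3cc(Br)ccc32)c2c(Br)c[nH]c12 | target

**Step count and risks**

Total step count: 9. Longest linear sequence: 9 steps (1 to 15).

Steps most likely to fail:

1. Step 4 (key condensation). The doubly flanked C4 amine may fail to condense with the ketone under equilibrium conditions, so the keto acid is diverted to its enol lactone or the reaction stalls before ring closure. Fallback, setting out from 6 and 7 and returning at 9: the amide bond is made first under forcing, irreversible conditions. Keto acid 7 is dehydrated (Ac2O, NaOAc, reflux) to the enol lactone 3a,4,5,6-tetrahydro-1-benzofuran-2(3H)-one F1. Amine 6 is converted with AlMe3 (toluene, 0 °C to rt) into dimethylaluminium N-(5-bromo-7-methoxy-1-tosyl-1H-indol-4-yl)amide F2. F2 opens F1 in a Weinreb-type aminolysis (80 °C, dilute aq HCl work-up) to the keto amide N-(5-bromo-7-methoxy-1-tosyl-1H-indol-4-yl)-2-(2-oxocyclohexyl)acetamide F3. TsOH in toluene with a Dean–Stark trap then adds the amide nitrogen to the ketone and dehydrates the hydroxylactam to 9.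

2. Step 5 (dehydrogenation). Aromatisation may stop at a dihydro stage, or DDQ may go on to oxidise the new C3' methylene of the oxindole (oxidative coupling). Fallback, setting out from 6 and returning at 10: the upper ring is brought in already aromatic. Purchased 2-(2-iodophenyl)acetic acid is converted ((COCl)2, cat. DMF, CH2Cl2) into 2-(2-iodophenyl)acetyl chloride F4. F4 acylates 6 (pyridine, CH2Cl2, 0 °C to rt) to N-(5-bromo-7-methoxy-1-tosyl-1H-indol-4-yl)-2-(2-iodophenyl)acetamide F5. An intramolecular Goldberg amidation (CuI 10 mol %, N,N'-dimethylethylenediamine 20 mol %, K3PO4, toluene, 100 °C) then closes the lactam at the C–I bond, which reacts much faster than the aryl bromide, and gives 10.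

3. Step 9 (final bromination). Site selectivity between the two free indole β-positions (C3 against C3') may be lost, or a second bromine may be introduced. Fallback, setting out from 11 and returning at 15: the lower C3 is brominated while the upper unit is still a lactam and therefore has no indole β-position. The tosyl group of 11 is removed with Bu4NF (THF, 60 °C), which avoids alkoxide opening of the N-aryl lactam, to give 5-bromo-1-(5-bromo-7-methoxy-1H-indol-4-yl)-1,3-dihydro-2H-indol-2-one F6. NBS (1.0 equiv, DMF, −40 °C) brominates C3 of the free indole to give 5-bromo-1-(3,5-dibromo-7-methoxy-1H-indol-4-yl)-1,3-dihydro-2H-indol-2-one F7. POBr3 with imidazole in ClCH2CH2Cl at 80 °C then converts the lactam into the 2'-bromoindole and gives 15; the imidazole buffer keeps the 3-bromoindole from acid-promoted loss of bromine.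

**Further compounds**

F1 | step 4 | 3a,4,5,6-tetrahydro-1-benzofuran-2(3H)-one (racemic) | O=C1CC2CCCC=C2O1
F2 | step 4 | dimethylaluminium N-(5-bromo-7-methoxy-1-tosyl-1H-indol-4-yl)amide | C[Al](C)Nc1c(Br)cc(OC)c2c1ccn2S(=O)(=O)c1ccc(C)cc1
F3 | step 4 | N-(5-bromo-7-methoxy-1-tosyl-1H-indol-4-yl)-2-(2-oxocyclohexyl)acetamide (racemic) | O=C(CC1CCCCC1=O)Nc1c(Br)cc(OC)c2c1ccn2S(=O)(=O)c1ccc(C)cc1
F4 | step 5 | 2-(2-iodophenyl)acetyl chloride | O=C(Cl)Cc1ccccc1I
F5 | step 5 | N-(5-bromo-7-methoxy-1-tosyl-1H-indol-4-yl)-2-(2-iodophenyl)acetamide | O=C(Cc1ccccc1I)Nc1c(Br)cc(OC)c2c1ccn2S(=O)(=O)c1ccc(C)cc1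
F6 | step 9 | 5-bromo-1-(5-bromo-7-methoxy-1H-indol-4-yl)-1,3-dihydro-2H-indol-2-one | O=C1Cc2cc(Br)ccc2N1c1c(Br)cc(OC)c2[nH]ccc12
F7 | step 9 | 5-bromo-1-(3,5-dibromo-7-methoxy-1H-indol-4-yl)-1,3-dihydro-2H-indol-2-one | O=C1Cc2cc(Br)ccc2N1c1c(Br)cc(OC)c2[nH]cc(Br)c12
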